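Ring B is closed last, across C7–C8. The step exploits C8 as the only sp2 carbon of ring B (C5–C10), flanked by methylene C7 and stereocentre C9: an alkylborane on C7 (from a C5 vinyl group) is coupled intramolecularly with a C8 thioester, so one operation closes the cis-decalin as its 8-ketone and lets C9 settle with the side chain equatorial; methylenation then installs C17. The precursor is a monocyclic ring A bearing C2, C4, C5 and C10, made by an aldehyde-directed Diels–Alder reaction and a Michael addition delivered from C19 through a temporary lactone that fixes C10.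

Key step: step 13

Remark (numbering): labdane numbers are used throughout (ring A = C1–C5, C10; ring B = C5–C10; C18 = methyl on C4, C19 = carboxyl carbon on C4, C20 = methyl on C10, C17 = CH2 on C8, side chain C11–C16 on C9); α is the face of ring A that carries C19, β the face of C18 and C20.
Remark (C9 unit): "C9 unit" means CH(COSEt)CH2CH2C(Me)=CHCO2Me bonded through its methine carbon C9; C9 is carried as both epimers (undefined in the SMILES) until it is set in step 13.
Remark (assumption): 5-hydroxy-3-methylfuran-2(5H)-one is taken as purchasable; it is otherwise made by dye-sensitised photo-oxygenation of 3-methyl-2-furoic acid.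

Step 1
Reactants: 1 5-oxohexanoic acid
Product: 2 (E)-7-methoxy-5-methyl-7-oxohept-5-enoic acid
Conditions: NaH (2.2 equiv), trimethyl phosphonoacetate, THF, 0 °C to reflux; E isomer separated by chromatography
Reagents that add atoms: trimethyl phosphonoacetate COC(=O)CP(=O)(OC)OC
Why: Horner–Wadsworth–Emmons olefination of the methyl ketone of the sodium carboxylate should favour the E enoate (ester trans to the chain), which is the C13=C14 geometry of the target.

Step 2
Reactants: 2 (E)-7-methoxy-5-methyl-7-oxohept-5-enoic acid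
Product: 3 methyl (E)-7-(ethylsulfanyl)-3-methyl-7-oxohept-2-enoate
Conditions: EtSH, EDC·HCl, DMAP (cat.), CH2Cl2, 0 °C to rt
Reagents that add atoms: ethanethiol CCS
Why: Steglich-type carbodiimide thioesterification activates only the free carboxylic acid (the future C8), leaving the methyl enoate untouched.

Step 3
Reactants: 3 methyl (E)-7-(ethylsulfanyl)-3-methyl-7-oxohept-2-enoate
Product: 5 methyl (E)-6-bromo-7-(ethylsulfanyl)-3-methyl-7-oxohept-2-enoate (racemic), via silyl ketene thioacetal 4 (not isolated)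
Conditions: LiN(SiMe3)2, Me3SiCl, THF, −78 °C; then NBS, −78 to 0 °C
Reagents that add atoms: N-bromosuccinimide O=C1CCC(=O)N1Br
Why: Kinetic enolisation α to the thioester, O-silylation and electrophilic bromination of the silyl ketene thioacetal should give the α-bromo thioester; its configuration (future C9) is irrelevant because C9 is set in step 13.

Step 4
Reactants: 6 5-hydroxy-3-methylfuran-2(5H)-one; 5 methyl (E)-6-bromo-7-(ethylsulfanyl)-3-methyl-7-oxohept-2-enoate
Product: 7 (E)-1-(ethylsulfanyl)-7-methoxy-5-methyl-1,7-dioxohept-5-en-2-yl (Z)-2-methyl-4-oxobut-2-enoate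
Conditions: Cs2CO3 (0.55 equiv), DMF, 0 °C to rt
Reagents that add atoms: none
Why: The pseudo-acid opens to its (Z)-formyl carboxylate, whose SN2 O-alkylation by the activated secondary bromide (as in the esterification of phthalaldehydic acid) should give the open-chain ester with the aldehyde and ester still cis.

Step 5
Reactants: 8 (E)-pent-3-en-2-one
Product: 9 tert-butyldimethyl[(E)-penta-1,3-dien-2-yloxy]silane
Conditions: t-BuMe2SiOTf, Et3N, CH2Cl2, 0 °C
Reagents that add atoms: tert-butyldimethylsilyl triflate CC(C)(C)[Si](C)(C)OS(=O)(=O)C(F)(F)F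
Why: Soft enolisation at the methyl group with O-silylation should give the cross-conjugated 2-silyloxy diene.

Step 6
Reactants: 7 (E)-1-(ethylsulfanyl)-7-methoxy-5-methyl-1,7-dioxohept-5-en-2-yl (Z)-2-methyl-4-oxobut-2-enoate; 9 tert-butyldimethyl[(E)-penta-1,3-dien-2-yloxy]silane
Product: 10 C9-unit ester of 5α-formyl-4β,10α-dimethyl-2-(tert-butyldimethylsilyloxy)cyclohex-1-ene-4α-carboxylic acid
Conditions: B-(o-tolyl)-diphenylprolinol oxazaborolidine·HNTf2 (oxazaborolidinium triflimide, 20 mol %, enantiomer giving the adduct as drawn), CH2Cl2, −78 °C; Et3N quench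
Reagents that add atoms: none
Why: In this Lewis-acid-catalysed Diels–Alder reaction the catalyst-bound aldehyde should direct the nucleophilic CH2 terminus of the diene to C4 (β to the formyl group), the Z geometry of 7 puts C6 and C19 cis (C4 and C5 set), endo addition places the C10 methyl cis to them, and the chiral oxazaborolidinium (formyl C–H···O binding model) selects the enantioface.

Step 7
Reactants: 10 C9-unit ester of 5α-formyl-4β,10α-dimethyl-2-(tert-butyldimethylsilyloxy)cyclohex-1-ene-4α-carboxylic acid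
Product: 11 C9-unit ester of 4β,10α-dimethyl-2-(tert-butyldimethylsilyloxy)-5α-vinylcyclohex-1-ene-4α-carboxylic acid
Conditions: CH2I2, Zn, Ti(OiPr)4, THF, 0 °C to rt
Reagents that add atoms: diiodomethane ICI
Why: Takai methylenation is aldehyde-selective and non-basic, so the thioester, the acidic C9–H and the C5 stereocentre next to the aldehyde should be left alone while C6=C7 is formed.

Step 8
Reactants: 11 C9-unit ester of 4β,10α-dimethyl-2-(tert-butyldimethylsilyloxy)-5α-vinylcyclohex-1-ene-4α-carboxylic acid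
Product: 12 C9-unit ester of 4β,10-dimethyl-2-oxo-5α-vinylcyclohex-1(10)-ene-4α-carboxylic acid
Conditions: Pd(OAc)2 (1.1 equiv), MeCN, rt
Reagents that add atoms: none
Why: Saegusa–Ito oxidation of the silyl enol ether should give the C2 enone with the double bond at C1=C10 only, because C3 is flanked by the quaternary C4.

Step 9
Reactants: 12 C9-unit ester of 4β,10-dimethyl-2-oxo-5α-vinylcyclohex-1(10)-ene-4α-carboxylic acid
Product: 15 19,9-lactone (bridged δ-lactone C19(=O)–O–C9 with C9 bonded to C10α) as its 2-triethylsilyl enol ether, via lithium thioester enolate 13 (not isolated), via lithium ketone enolate 14 (not isolated)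
Conditions: LiN(SiMe3)2 (1.05 equiv), THF, −78 to −30 °C; then Et3SiCl, −78 to 0 °C
Reagents that add atoms: chlorotriethylsilane CC[Si](Cl)(CC)CC
Why: Intramolecular Michael addition (6-exo-trig) of the α-acyloxy thioester enolate can reach C10 only on the α face because it is tethered to C19, so the quaternary centre C10 should form with C9 cis to C19 and C6, and the resulting C2 enolate is trapped as its silyl enol ether.

Step 10
Reactants: 15 19,9-lactone as its 2-triethylsilyl enol ether
Product: 17 4β,10β-dimethyl-2-oxo-5α-vinyl-10α-(C9 unit)cyclohexane-4α-carboxylic acid, via silyl enol ether acid 16 (not isolated)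
Conditions: SmI2 (2.2 equiv), HMPA, MeOH, THF, −78 °C; then 1 M HCl, THF, 0 °C
Reagents that add atoms: none
Why: Reductive cleavage of the C9–O bond α to the thioester carbonyl by divalent samarium (the known deoxygenation of α-acyloxy carbonyl compounds) removes the temporary lactone and frees C19 as the acid, and the acidic work-up hydrolyses the silyl enol ether to the C2 ketone.

Step 11
Reactants: 17 4β,10β-dimethyl-2-oxo-5α-vinyl-10α-(C9 unit)cyclohexane-4α-carboxylic acid
Product: 19 2β-hydroxy-4β,10β-dimethyl-5α-vinyl-10α-(C9 unit)cyclohexane-4α-carboxylic acid, via sodium acyloxytrihydroborate 18 (not isolated)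
Conditions: NaBH4 (1.1 equiv), THF, 0 °C to rt, high dilution; aqueous HCl work-up
Reagents that add atoms: none
Why: Proposed new method: the C19 acid should react with NaBH4 (loss of H2) to an acyloxytrihydroborate held on the α face, which can pass hydride to the C2 carbonyl only from that face and so gives the 2β-alcohol, while the weakened borohydride should spare the thioester and enoate; the closest known reaction type is the hydroxyl-directed acyloxyborohydride reduction of β-hydroxy ketones (Saksena–Evans), here with a carboxylate as the anchor.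

Step 12
Reactants: 19 2β-hydroxy-4β,10β-dimethyl-5α-vinyl-10α-(C9 unit)cyclohexane-4α-carboxylic acid
Product: 20 methyl 2β-hydroxy-4β,10β-dimethyl-5α-vinyl-10α-(C9 unit)cyclohexane-4α-carboxylate
Conditions: Me3SiCHN2, toluene/MeOH, 0 °C
Reagents that add atoms: (trimethylsilyl)diazomethane C[Si](C)(C)C=[N+]=[N-]
Why: Diazoalkane O-methylation esterifies the hindered C19 acid without touching the alcohol or thioester, and the trans 2β-hydroxyl cannot lactonise onto C19.

Step 13
Reactants: 20 methyl 2β-hydroxy-4β,10β-dimethyl-5α-vinyl-10α-(C9 unit)cyclohexane-4α-carboxylate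
Product: 22 dimethyl 2β-hydroxy-8-oxo-17-nor-5βH-labd-13E-ene-15,19-dioate, via B-alkyl-9-BBN borinate 21 (not isolated)
Conditions: 9-BBN dimer (2.2 equiv), THF, 0 °C to rt; then Pd(PPh3)4 (10 mol %), CuTC [Cu(O2CC4H3S), copper thiophene-2-carboxylate, 2 equiv], Cs2CO3, THF, 45 °C, slow addition at high dilution; then DBU, CH2Cl2, rt
Reagents that add atoms: none
Why: Anti-Markovnikov hydroboration of the C6=C7 vinyl group puts boron on C7 (the hydroxyl is masked as its borinate), then the thioester adds oxidatively to zerovalent palladium with monovalent copper taking the thiolate, the B-alkyl group transmetalates and acyl–alkyl reductive elimination forms C7–C8. The closest known reaction is the Pd-catalysed, copper-carboxylate-mediated coupling of thioesters with B-alkyl-9-BBN reagents (Liebeskind–Srogl type), used here within one molecule. Ring B (C5–C6–C7–C8–C9–C10) closes formally 6-exo-trig at the acyl carbon, helped by the cis arms on C5 and C10. No stereocentre is made in the bond formation, but C9, now α to the ring ketone, should equilibrate (Cs2CO3, then DBU) to the epimer with the side chain equatorial on ring B (9α-H), since the axial alternative collides with axial C4 in the chair–chair cis-decalin held by the equatorial 2β-oxygen. The step needs hydroboration of the monosubstituted alkene in preference to the trisubstituted enoate (steric and electronic bias of 9-BBN) and acyl activation of the thioester only (methyl esters are inert to zerovalent palladium).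

Step 14
Reactants: 22 dimethyl 2β-hydroxy-8-oxo-17-nor-5βH-labd-13E-ene-15,19-dioate
Product: 23 dimethyl 2β-hydroxy-5βH-labda-8(17),13E-diene-15,19-dioate
Conditions: Ph3PCH3Br, KOtBu (4 equiv each), toluene, 0 to 60 °C
Reagents that add atoms: methyltriphenylphosphonium bromide C[P+](c1ccccc1)(c1ccccc1)c1ccccc1.[Br-]
Why: Wittig methylenation of the hindered C8 ketone installs C17; any base-induced epimerisation at C9 can only return the favoured equatorial epimer.

Step 15
Reactants: 23 dimethyl 2β-hydroxy-5βH-labda-8(17),13E-diene-15,19-dioate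
Product: 24 2β-hydroxy-5βH-labda-8(17),13E-diene-15,19-dioic acid (CNP0086784.2)
Conditions: n-PrSH, n-BuLi (gives LiSPr, 6 equiv), HMPA, rt; then 1 M HCl
Reagents that add atoms: none
Why: SN2 demethylation by thiolate cleaves both methyl esters, including the axial neopentyl C19 ester that resists saponification, without touching any stereocentre or either alkene.

Compound list
1 | 5-oxohexanoic acid | CC(=O)CCCC(=O)O | starting material
2 | (E)-7-methoxy-5-methyl-7-oxohept-5-enoic acid | OC(=O)CCC/C(C)=C/C(=O)OC | intermediate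
3 | methyl (E)-7-(ethylsulfanyl)-3-methyl-7-oxohept-2-enoate | CCSC(=O)CCC/C(C)=C/C(=O)OC | intermediate
4 | methyl (2E)-7-(ethylsulfanyl)-3-methyl-7-(trimethylsilyloxy)hepta-2,6-dienoate (silyl ketene thioacetal, not isolated) | CCSC(O[Si](C)(C)C)=CCC/C(C)=C/C(=O)OC | intermediate
5 | methyl (E)-6-bromo-7-(ethylsulfanyl)-3-methyl-7-oxohept-2-enoate (racemic) | CCSC(=O)C(Br)CC/C(C)=C/C(=O)OC | intermediate
6 | 5-hydroxy-3-methylfuran-2(5H)-one | CC1=CC(O)OC1=O | starting material
7 | (E)-1-(ethylsulfanyl)-7-methoxy-5-methyl-1,7-dioxohept-5-en-2-yl (Z)-2-methyl-4-oxobut-2-enoate | O=C/C=C(/C)C(=O)OC(CC/C(C)=C/C(=O)OC)C(=O)SCC | intermediate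
8 | (E)-pent-3-en-2-one | C/C=C/C(C)=O | starting material
9 | tert-butyldimethyl[(E)-penta-1,3-dien-2-yloxy]silane | C/C=C/C(=C)O[Si](C)(C)C(C)(C)C | intermediate
10 | C9-unit ester of 5α-formyl-4β,10α-dimethyl-2-(tert-butyldimethylsilyloxy)cyclohex-1-ene-4α-carboxylic acid | O=C[C@H]2[C@@H](C)C=C(O[Si](C)(C)C(C)(C)C)C[C@@]2(C)C(=O)OC(CC/C(C)=C/C(=O)OC)C(=O)SCC | intermediate
11 | C9-unit ester of 4β,10α-dimethyl-2-(tert-butyldimethylsilyloxy)-5α-vinylcyclohex-1-ene-4α-carboxylic acid | C=C[C@H]2[C@@H](C)C=C(O[Si](C)(C)C(C)(C)C)C[C@@]2(C)C(=O)OC(CC/C(C)=C/C(=O)OC)C(=O)SCC | intermediate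
12 | C9-unit ester of 4β,10-dimethyl-2-oxo-5α-vinylcyclohex-1(10)-ene-4α-carboxylic acid | C=C[C@H]2C(C)=CC(=O)C[C@@]2(C)C(=O)OC(CC/C(C)=C/C(=O)OC)C(=O)SCC | intermediate
13 | lithium thioester enolate of 12 (not isolated) | C=C[C@H]2C(C)=CC(=O)C[C@@]2(C)C(=O)OC(CC/C(C)=C/C(=O)OC)=C([O-])SCC.[Li+] | intermediate
14 | lithium C2 enolate of the 19,9-lactone (not isolated) | C=C[C@H]2[C@]3(C)C=C([O-])C[C@@]2(C)C(=O)OC3(CC/C(C)=C/C(=O)OC)C(=O)SCC.[Li+] | intermediate
15 | 19,9-lactone (C19(=O)–O–C9, C9 on C10α, C9 also bearing COSEt and the C11–C16 chain) as its 2-triethylsilyl enol ether, 5α-vinyl, 4β,10β-dimethyl | C=C[C@H]2[C@]3(C)C=C(O[Si](CC)(CC)CC)C[C@@]2(C)C(=O)OC3(CC/C(C)=C/C(=O)OC)C(=O)SCC | intermediate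
16 | 4β,10β-dimethyl-2-(triethylsilyloxy)-5α-vinyl-10α-(C9 unit)cyclohex-1-ene-4α-carboxylic acid (not isolated) | C=C[C@H]2[C@](C)(C=C(O[Si](CC)(CC)CC)C[C@@]2(C)C(=O)O)C(CC/C(C)=C/C(=O)OC)C(=O)SCC | intermediate
17 | 4β,10β-dimethyl-2-oxo-5α-vinyl-10α-(C9 unit)cyclohexane-4α-carboxylic acid | C=C[C@H]2[C@](C)(CC(=O)C[C@@]2(C)C(=O)O)C(CC/C(C)=C/C(=O)OC)C(=O)SCC | intermediate
18 | sodium acyloxytrihydroborate of 17 (not isolated) | C=C[C@H]2[C@](C)(CC(=O)C[C@@]2(C)C(=O)O[BH3-])C(CC/C(C)=C/C(=O)OC)C(=O)SCC.[Na+] | intermediate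
19 | 2β-hydroxy-4β,10β-dimethyl-5α-vinyl-10α-(C9 unit)cyclohexane-4α-carboxylic acid | C=C[C@H]2[C@](C)(C[C@H](O)C[C@@]2(C)C(=O)O)C(CC/C(C)=C/C(=O)OC)C(=O)SCC | intermediate
20 | methyl 2β-hydroxy-4β,10β-dimethyl-5α-vinyl-10α-(C9 unit)cyclohexane-4α-carboxylate | C=C[C@H]2[C@](C)(C[C@H](O)C[C@@]2(C)C(=O)OC)C(CC/C(C)=C/C(=O)OC)C(=O)SCC | intermediate
21 | B-alkyl-9-BBN at C7 with the 2β-oxygen as its 9-BBN borinate (not isolated) | B1(CC[C@H]3[C@](C)(C[C@H](OB4C5CCCC4CCC5)C[C@@]3(C)C(=O)OC)C(CC/C(C)=C/C(=O)OC)C(=O)SCC)C2CCCC1CCC2 | intermediate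
22 | dimethyl 2β-hydroxy-8-oxo-17-nor-5βH-labd-13E-ene-15,19-dioate | O=C1CC[C@H]2[C@](C)(C[C@H](O)C[C@@]2(C)C(=O)OC)[C@H]1CC/C(C)=C/C(=O)OC | intermediate
23 | dimethyl 2β-hydroxy-5βH-labda-8(17),13E-diene-15,19-dioate | C=C1CC[C@H]2[C@](C)(C[C@H](O)C[C@@]2(C)C(=O)OC)[C@H]1CC/C(C)=C/C(=O)OC | intermediate
24 | 2β-hydroxy-5βH-labda-8(17),13E-diene-15,19-dioic acid (CNP0086784.2) | C=C1CC[C@H]2[C@](C)(C[C@H](O)C[C@@]2(C)C(=O)O)[C@H]1CC/C(C)=C/C(=O)O | target

Total step count: 15. Longest linear sequence: 14 steps (steps 1–4, then 6–15); step 5 is the one-step branch for the diene.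

Steps most likely to fail

Step 11 (proposed new method). Hydride transfer between molecules from the open β face, or attack on the thioester, may outrun the internal delivery and give poor facial selectivity at C2. The fallback uses known chemistry, sets out from 17 and comes back at 20. Compound 17 would be esterified with Me3SiCHN2 to the keto diester F1 and reduced with NaBH4/CeCl3 (MeOH, −78 °C). Any 2β-alcohol formed is already 20; the 2α-alcohol F2 would be separated and inverted by a Mitsunobu reaction with chloroacetic acid (PPh3, DIAD, toluene) to the 2β-chloroacetate F3, whose chloroacetyl group is removed with thiourea/NaHCO3 in EtOH to give 20.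

Step 9. The tertiary thioester enolate may fail to add to the hindered C10, through reversal of the Michael step, a 1,2-acyl shift of the α-acyloxy enolate, or proton loss at C5. The fallback sets out from 6 and comes back at 15. Compound 6 would be alkylated (Cs2CO3, DMF) with S-ethyl 2-bromoethanethioate to the glycolate-type dienophile F4. The conditions of steps 6, 7 and 8 would then give the Diels–Alder adduct F5, the vinyl compound F6 and the enone F7. The Michael closure (LiN(SiMe3)2; then Et3SiCl) now uses a secondary carbanion and should give the bridged lactone F8. Its remaining C9–H would be removed (DBU cat., MeCN) and the enolate added to methyl vinyl ketone from the open face of the lactone to give the methyl ketone F9. Wittig olefination with Ph3P=CHCO2Me (toluene, 110 °C; E isomer separated) then gives 15.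

Step 13 (key step). β-Hydride elimination or protodeboronation of the alkyl–metal species, or slow oxidative addition of the α-branched thioester, may outrun ring closure. The fallback sets out from 20 and comes back at 22. Hydroboration of 20 with 9-BBN followed by NaOMe/I2 would give the primary iodide F10. SmI2 with catalytic NiI2 (THF, 0 °C) would turn the C–I bond into an alkylsamarium that attacks the thioester within the molecule (Barbier-type nucleophilic acyl substitution), and DBU equilibration of C9 would then give 22.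

Further compounds
F1 | step 11 | methyl 4β,10β-dimethyl-2-oxo-5α-vinyl-10α-(C9 unit)cyclohexane-4α-carboxylate | C=C[C@H]2[C@](C)(CC(=O)C[C@@]2(C)C(=O)OC)C(CC/C(C)=C/C(=O)OC)C(=O)SCC
F2 | step 11 | methyl 2α-hydroxy-4β,10β-dimethyl-5α-vinyl-10α-(C9 unit)cyclohexane-4α-carboxylate | C=C[C@H]2[C@](C)(C[C@@H](O)C[C@@]2(C)C(=O)OC)C(CC/C(C)=C/C(=O)OC)C(=O)SCC
F3 | step 11 | methyl 2β-(chloroacetoxy)-4β,10β-dimethyl-5α-vinyl-10α-(C9 unit)cyclohexane-4α-carboxylate | C=C[C@H]2[C@](C)(C[C@H](OC(=O)CCl)C[C@@]2(C)C(=O)OC)C(CC/C(C)=C/C(=O)OC)C(=O)SCC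
F4 | step 9 | 2-(ethylsulfanyl)-2-oxoethyl (Z)-2-methyl-4-oxobut-2-enoate | O=C/C=C(/C)C(=O)OCC(=O)SCC
F5 | step 9 | 2-(ethylsulfanyl)-2-oxoethyl 5α-formyl-4β,10α-dimethyl-2-(tert-butyldimethylsilyloxy)cyclohex-1-ene-4α-carboxylate | O=C[C@H]2[C@@H](C)C=C(O[Si](C)(C)C(C)(C)C)C[C@@]2(C)C(=O)OCC(=O)SCC
F6 | step 9 | 2-(ethylsulfanyl)-2-oxoethyl 4β,10α-dimethyl-2-(tert-butyldimethylsilyloxy)-5α-vinylcyclohex-1-ene-4α-carboxylate | C=C[C@H]2[C@@H](C)C=C(O[Si](C)(C)C(C)(C)C)C[C@@]2(C)C(=O)OCC(=O)SCC
F7 | step 9 | 2-(ethylsulfanyl)-2-oxoethyl 4β,10-dimethyl-2-oxo-5α-vinylcyclohex-1(10)-ene-4α-carboxylate | C=C[C@H]2C(C)=CC(=O)C[C@@]2(C)C(=O)OCC(=O)SCC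
F8 | step 9 | 19,9-lactone with C9 bearing H and COSEt, as its 2-triethylsilyl enol ether | C=C[C@H]2[C@]3(C)C=C(O[Si](CC)(CC)CC)C[C@@]2(C)C(=O)OC3C(=O)SCC
F9 | step 9 | 19,9-lactone with C9 bearing COSEt and a 3-oxobutyl group, as its 2-triethylsilyl enol ether | C=C[C@H]2[C@]3(C)C=C(O[Si](CC)(CC)CC)C[C@@]2(C)C(=O)OC3(CCC(C)=O)C(=O)SCC
F10 | step 13 | methyl 2β-hydroxy-5α-(2-iodoethyl)-4β,10β-dimethyl-10α-(C9 unit)cyclohexane-4α-carboxylate | ICC[C@H]2[C@](C)(C[C@H](O)C[C@@]2(C)C(=O)OC)C(CC/C(C)=C/C(=O)OC)C(=O)SCC
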